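Per hour was the unit I reckoned in: the rate of product formation divided by the starting material remaining, which I call a flask's constant. These were the flasks, the readings and the questions.

| flask | starting material | partner | catalyst | product | time |
|---|---|---|---|---|---|
| alpha | 0.300 M | 0.900 M | 6.00 × 10⁻⁴ M |  |  |
| delta | 0.120 M | 0.720 M | 6.00 × 10⁻⁴ M |  |  |
| beta | 0.300 M | 0.900 M | 3.00 × 10⁻⁴ M |  |  |
| zeta | 0.300 M | 0.900 M | 6.00 × 10⁻⁴ M | 0.0900 M |  |
| eta | 0.300 M | 0.900 M | 9.20 × 10⁻⁵ M |  | 5.7 h |

| run | time / h | [product] / M |
|---|---|---|
| alpha run | 0.25 | 0.0054 |
| alpha run | 0.77 | 0.0238 |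
| alpha run | 1.5 | 0.0392 |
| alpha run | 2.3 | 0.0630 |
| alpha run | 3.3 | 0.0836 |
| alpha run | 4.5 | 0.1071 |
| alpha run | 5.7 | 0.1295 |
| delta run | 0.25 | 5 × 10⁻⁴ |
| delta run | 0.77 | 0.0101 |
| delta run | 1.5 | 0.0142 |
| delta run | 2.3 | 0.0186 |
| delta run | 3.3 | 0.0306 |
| delta run | 4.5 | 0.0414 |
| delta run | 5.7 | 0.0474 |
| beta run | 0.25 | 0.0068 |
| beta run | 0.77 | 0.0163 |
| beta run | 1.5 | 0.0303 |
| beta run | 2.3 | 0.0465 |
| beta run | 3.3 | 0.0629 |
| beta run | 4.5 | 0.0862 |
| beta run | 5.7 | 0.1010 |
| zeta run | 0.25 | 0.0997 |
| zeta run | 0.77 | 0.1120 |
| zeta run | 1.5 | 0.1325 |
| zeta run | 2.3 | 0.1511 |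
| zeta run | 3.3 | 0.1730 |
| zeta run | 4.5 | 0.1950 |
| zeta run | 5.7 | 0.2181 |

(readings scatter by 0.002 M)

- reaction order in [catalyst] at the outset, round the charge of the alpha run, defined at two percent of the starting material turned into product
- the delta run starts with 0.180 M less of starting material and of partner than the alpha run, and with no product. Compared where both hold the same amount of starting material, once fifteen percent of what the delta run was charged with has turned into product, is the delta run faster, slower or alike (within a tenth)?
- product in the eta run at 5.7 h, as a share of the starting material charged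
- which of these the readings show (an uncatalysed path runs beside / the catalyst rests as a dimer / the product speeds the reaction / the catalyst dies in pairs / the catalyst dies by itself)

- Overall: starting material + partner -> product, with catalyst as catalyst.
- Constant volume, constant temperature.
- The analysis sees a species whether free or bound.
- An order is taken over about fifteen percent of the charge, up and down.

I asked about the end first. Alpha and eta each held 0.300 M of starting material against 0.900 M of partner, more partner than starting material, so starting material was the limiting reagent and product in eta had a ceiling of 0.300 M.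

Then I asked how fast that end is approached, using the last readings:

alpha constant = ln(0.300 M / (0.300 M − 0.1295 M)) / 5.7 h = 0.0991 h⁻¹

beta constant = ln(0.300 M / (0.300 M − 0.1010 M)) / 5.7 h = 0.0720 h⁻¹

Alpha's reading at 2.3 h gave 0.102 h⁻¹, so I treated its constant as steady. Zeta, less its added product, read 0.128 M at 5.7 h, beside 0.1295 M in alpha.

Two extreme flasks could be solved in the head. If the catalyst carried the whole reaction, the constant would follow the charge: beta, with half of alpha's catalyst, would show 0.0495 h⁻¹, and eta would reach 8.30 %. If the catalyst did nothing, beta would show alpha's constant, and eta would reach alpha's 43.2 %. Beta read 0.0720 h⁻¹, more than the first extreme and less than the second, so the real flask lay between them.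

Alpha and beta gave 2 points, and those do not tell a line from a curve. I committed to the straight line, a path through the catalyst beside a path without it, and named the catalyst-free constant, the value on that line at no catalyst:

catalyst-free constant = 2 × beta constant − alpha constant = 0.0449 h⁻¹

eta constant = catalyst-free constant + (alpha constant − catalyst-free constant) × 0.153 = 0.0532 h⁻¹

eta share = 1 − exp(−eta constant × 5.7 h) = 26.2 %

The forecast gave 0.5 for the order, alike for delta, the catalyst rests as a dimer for the cause, in its words “That points to a half-order resting dimer”, and 20.5 % for eta, a lower share than my own.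

The simulation gave 26.1 % for eta, with delta alike and the readings showing that an uncatalysed path runs beside.

    catalyst + starting material ⇌ catalyst-substrate complex (108.4 M⁻¹ h⁻¹, 57.24 h⁻¹)
    catalyst-substrate complex + partner → product + catalyst (583.2 M⁻¹ h⁻¹)
    starting material + partner → product (0.05184 M⁻¹ h⁻¹)

A fit with the catalyst resting as a dimer left a root mean square residual of 0.90 in units of the scatter and put eta at 20.1 %. Put to alpha once more, the catalyst-free constant gives the catalyst a share of 0.547 of the alpha constant, an average up to 5.7 h and on a straight line the order in catalyst over that stretch, while the order at the outset round alpha's charge came to 0.54.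

(The readings were generated by integration for substances that don't exist; scatter was added.)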